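**Retrosynthetic overview**

- The target is (−)-quinic acid (the one carbocycle, taken intact from the chiral pool with C1, C3, C4 and C5 already set) carrying E-caffeates on O3 and O5 and a succinate half-ester on O4, with O1–H and the C1 carboxyl free.
- The strategy rests on the fact that each O3/O5 ester is an aryl–CH=CH–C(=O)–O unit. Cutting the two aryl–Cβ bonds leaves a 3,5-bis-acrylate and two protected 4-bromocatechols (twofold Mizoroki–Heck), so the crowded ring hydroxyls (O3–H axial, both next to the O4 ester) only have to accept small acryloyl groups.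
- The bis-acrylate comes from the 4-O-succinoyl 3,5-diol, which comes from the 3,5-bis-silyl ether by O4 acylation, which comes from regioselective silylation of a quinate ester, which comes from quinic acid.
- The C1 carboxyl is carried as a 4-methoxybenzyl ester, made by alkylating the cesium carboxylate, since this needs no acid and so avoids quinide formation. The succinate terminus is a tert-butyl ester and the catechols are silyl ethers. HF·pyridine and then TFA unmask everything without a hydrolytic step that could touch the three ring esters.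
- No ring is formed anywhere in the route; the two arene rings arrive with 4-bromocatechol.

Key step: step 7

Remark on numbering: quinic acid numbering is used throughout (C1 bears OH and the carboxyl; O3 is axial and cis to O4; O5 is trans to O4).
Remark on twofold steps: where one reagent acts on two or four like groups in one operation (steps 2, 4, 5, 6, 7, 8, 9), the partly reacted species are not numbered separately.

**Route**

Step 1
Reactants: 1 (−)-quinic acid; 2 4-methoxybenzyl chloride
Product: 4 4-methoxybenzyl (−)-quinate, via cesium quinate 3 (not isolated)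
Conditions: Cs2CO3 (0.55 equiv), DMF, rt; then 2 (1.1 equiv), NaI (cat.), rt to 40 °C
Reagents that add atoms: 4-methoxybenzyl chloride, COc1ccc(CCl)cc1
Why: SN2 O-alkylation of the cesium carboxylate (cesium-salt esterification) is far faster than alkylation of the neutral hydroxyls and, being free of acid, cannot lactonise the acid to quinide; no stereocentre is touched.

Step 2
Reactants: 4 4-methoxybenzyl (−)-quinate; 5 tert-butyldimethylsilyl chloride
Product: 6 4-methoxybenzyl 3,5-bis-O-(tert-butyldimethylsilyl)quinate
Conditions: 5 (2.3 equiv), Et3N, DMAP (cat.), DMF, 0 °C to rt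
Reagents that add atoms: tert-butyldimethylsilyl chloride, CC(C)(C)[Si](C)(C)Cl
Why: Regioselective silylation of the two outer secondary hydroxyls, the pattern known for simple alkyl quinates; once O3 and O5 carry the bulky silyl groups the flanked O4–H is shielded, and the tertiary O1–H does not react.

Step 3
Reactants: 6 4-methoxybenzyl 3,5-bis-O-(tert-butyldimethylsilyl)quinate; 7 mono-tert-butyl succinate
Product: 8 4-methoxybenzyl 4-O-(4-tert-butoxy-4-oxobutanoyl)-3,5-bis-O-(tert-butyldimethylsilyl)quinate
Conditions: 7 (2 equiv), N,N'-diisopropylcarbodiimide, DMAP, CH2Cl2, rt to 35 °C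
Reagents that add atoms: mono-tert-butyl succinate, CC(C)(C)OC(=O)CCC(=O)O
Why: Steglich esterification (carbodiimide activation, DMAP acyl transfer) acylates the only secondary hydroxyl left, O4–H, while the tertiary α-hydroxy ester O1–H is too hindered to compete; retention at C4 because the C–O bond is not broken.

Step 4
Reactants: 8 4-methoxybenzyl 4-O-(4-tert-butoxy-4-oxobutanoyl)-3,5-bis-O-(tert-butyldimethylsilyl)quinate
Product: 9 4-methoxybenzyl 4-O-(4-tert-butoxy-4-oxobutanoyl)quinate (free O1–H, O3–H, O5–H)
Conditions: HF·pyridine, pyridine, THF, 0 °C to rt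
Reagents that add atoms: none
Why: Fluoride cleavage of the two Si–O bonds in a buffered, weakly acidic medium removes both secondary silyl ethers without the base catalysis that would let the O4 succinate migrate to O3 or O5, and leaves the tert-butyl and 4-methoxybenzyl esters intact.

Step 5
Reactants: 9 4-methoxybenzyl 4-O-(4-tert-butoxy-4-oxobutanoyl)quinate; 10 acryloyl chloride
Product: 11 4-methoxybenzyl 3,5-di-O-acryloyl-4-O-(4-tert-butoxy-4-oxobutanoyl)quinate
Conditions: 10 (2.6 equiv), Et3N, DMAP (cat.), BHT (trace), CH2Cl2, −20 to 0 °C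
Reagents that add atoms: acryloyl chloride, C=CC(=O)Cl
Why: Acylation of the two secondary alcohols by a small, very reactive acid chloride under nucleophilic catalysis; at low temperature it should outrun succinate migration and leave the far slower tertiary O1–H free, with retention at C3 and C5.

Step 6
Reactants: 12 4-bromocatechol; 5 tert-butyldimethylsilyl chloride
Product: 13 4-bromo-1,2-bis(tert-butyldimethylsilyloxy)benzene
Conditions: 5 (2.5 equiv), imidazole, DMF, rt
Reagents that add atoms: tert-butyldimethylsilyl chloride, CC(C)(C)[Si](C)(C)Cl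
Why: Corey silylation of both phenols (imidazole-activated silyl transfer) gives a base-free, non-chelating aryl bromide suited to palladium coupling.

Step 7
Reactants: 11 4-methoxybenzyl 3,5-di-O-acryloyl-4-O-(4-tert-butoxy-4-oxobutanoyl)quinate; 13 4-bromo-1,2-bis(tert-butyldimethylsilyloxy)benzene (3 equiv)
Product: 14 4-methoxybenzyl 3,5-bis-O-[(E)-3-(3,4-bis(tert-butyldimethylsilyloxy)phenyl)acryloyl]-4-O-(4-tert-butoxy-4-oxobutanoyl)quinate
Conditions: Pd(OAc)2 (10 mol %), P(o-tol)3 (25 mol %), Et3N (5 equiv), BHT (trace), DMF, 90 °C, argon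
Reagents that add atoms: 4-bromo-1,2-bis(tert-butyldimethylsilyloxy)benzene, Brc1ccc(O[Si](C)(C)C(C)(C)C)c(O[Si](C)(C)C(C)(C)C)c1
Why: Mizoroki–Heck arylation: Pd(OAc)2 is reduced in the flask to a zerovalent palladium/P(o-tol)3 species that inserts into the C–Br bond of 13, the arylpalladium bromide adds syn across each acrylate C=C with the aryl group going to the terminal CH2, and syn β-hydride elimination after C–C rotation releases the cinnamate while Et3N takes up HBr and returns zerovalent palladium. The closest known reaction type is the Heck coupling of aryl bromides with acrylate esters under Pd(OAc)2/P(o-tol)3/Et3N, here run twice on one substrate. No ring closes and no stereocentre is created; the four ring stereocentres are spectators. The step needs β-regiochemistry, E geometry and complete twofold conversion: the polarised monosubstituted acrylate directs the aryl group to its unsubstituted carbon, the syn-insertion/syn-elimination sequence places aryl and ester trans in the product, and the two acrylates on O3 and O5 are remote and react independently, so excess 13 should drive both. The substrate has no free secondary hydroxyl, so the amine cannot trigger acyl migration, and the aryl silyl ethers, both acid-labile esters and the tertiary O1–H are inert to the anhydrous medium.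

Step 8
Reactants: 14 4-methoxybenzyl 3,5-bis-O-[(E)-3-(3,4-bis(tert-butyldimethylsilyloxy)phenyl)acryloyl]-4-O-(4-tert-butoxy-4-oxobutanoyl)quinate
Product: 15 4-methoxybenzyl 3,5-di-O-[(E)-caffeoyl]-4-O-(4-tert-butoxy-4-oxobutanoyl)quinate
Conditions: HF·pyridine, pyridine, THF, 0 °C to rt; quench with Me3SiOMe
Reagents that add atoms: none
Why: Fluoride-mediated desilylation of the four aryl silyl ethers under non-basic conditions, so that the freed catechols are not oxidised and no ester is cleaved or shifted.

Step 9
Reactants: 15 4-methoxybenzyl 3,5-di-O-[(E)-caffeoyl]-4-O-(4-tert-butoxy-4-oxobutanoyl)quinate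
Product: 16 3,5-di-O-[(E)-caffeoyl]-4-O-succinoylquinic acid (CNP0133919.1)
Conditions: TFA/CH2Cl2 (1:1), i-Pr3SiH (5 equiv), 0 °C to rt; evaporation, reversed-phase chromatography
Reagents that add atoms: none
Why: Acidolysis by alkyl–oxygen ionisation cleaves only the tert-butyl and 4-methoxybenzyl esters, since the secondary ring esters cannot ionise; the silane should reduce both carbocations before they can alkylate the catechol rings, and O5 is acylated so no lactone can form.

**Compound list**

1 | (−)-quinic acid, (1S,3R,4S,5R)-1,3,4,5-tetrahydroxycyclohexane-1-carboxylic acid | O[C@H]1[C@H](O)C[C@](O)(C(=O)O)C[C@H]1O | starting material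
2 | 4-methoxybenzyl chloride | COc1ccc(CCl)cc1 | starting material
3 | cesium quinate | O[C@H]1[C@H](O)C[C@](O)(C(=O)[O-])C[C@H]1O.[Cs+] | intermediate
4 | 4-methoxybenzyl (−)-quinate | O[C@H]1[C@H](O)C[C@](O)(C(=O)OCc2ccc(OC)cc2)C[C@H]1O | intermediate
5 | tert-butyldimethylsilyl chloride | CC(C)(C)[Si](C)(C)Cl | starting material
6 | 4-methoxybenzyl 3,5-bis-O-(tert-butyldimethylsilyl)quinate (quinic acid configuration) | O[C@H]1[C@H](O[Si](C)(C)C(C)(C)C)C[C@](O)(C(=O)OCc2ccc(OC)cc2)C[C@H]1O[Si](C)(C)C(C)(C)C | intermediate
7 | mono-tert-butyl succinate | CC(C)(C)OC(=O)CCC(=O)O | starting material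
8 | 4-methoxybenzyl 4-O-(4-tert-butoxy-4-oxobutanoyl)-3,5-bis-O-(tert-butyldimethylsilyl)quinate | CC(C)(C)OC(=O)CCC(=O)O[C@H]1[C@H](O[Si](C)(C)C(C)(C)C)C[C@](O)(C(=O)OCc2ccc(OC)cc2)C[C@H]1O[Si](C)(C)C(C)(C)C | intermediate
9 | 4-methoxybenzyl 4-O-(4-tert-butoxy-4-oxobutanoyl)quinate | CC(C)(C)OC(=O)CCC(=O)O[C@H]1[C@H](O)C[C@](O)(C(=O)OCc2ccc(OC)cc2)C[C@H]1O | intermediate
10 | acryloyl chloride | C=CC(=O)Cl | starting material
11 | 4-methoxybenzyl 3,5-di-O-acryloyl-4-O-(4-tert-butoxy-4-oxobutanoyl)quinate | CC(C)(C)OC(=O)CCC(=O)O[C@H]1[C@H](OC(=O)C=C)C[C@](O)(C(=O)OCc2ccc(OC)cc2)C[C@H]1OC(=O)C=C | intermediate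
12 | 4-bromocatechol | Oc1ccc(Br)cc1O | starting material
13 | 4-bromo-1,2-bis(tert-butyldimethylsilyloxy)benzene | Brc1ccc(O[Si](C)(C)C(C)(C)C)c(O[Si](C)(C)C(C)(C)C)c1 | intermediate
14 | 4-methoxybenzyl 3,5-bis-O-[(E)-3-(3,4-bis(tert-butyldimethylsilyloxy)phenyl)acryloyl]-4-O-(4-tert-butoxy-4-oxobutanoyl)quinate | CC(C)(C)OC(=O)CCC(=O)O[C@H]1[C@H](OC(=O)/C=C/c2ccc(O[Si](C)(C)C(C)(C)C)c(O[Si](C)(C)C(C)(C)C)c2)C[C@](O)(C(=O)OCc2ccc(OC)cc2)C[C@H]1OC(=O)/C=C/c1ccc(O[Si](C)(C)C(C)(C)C)c(O[Si](C)(C)C(C)(C)C)c1 | intermediate
15 | 4-methoxybenzyl 3,5-di-O-[(E)-caffeoyl]-4-O-(4-tert-butoxy-4-oxobutanoyl)quinate | CC(C)(C)OC(=O)CCC(=O)O[C@H]1[C@H](OC(=O)/C=C/c2ccc(O)c(O)c2)C[C@](O)(C(=O)OCc2ccc(OC)cc2)C[C@H]1OC(=O)/C=C/c1ccc(O)c(O)c1 | intermediate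
16 | 3,5-di-O-[(E)-caffeoyl]-4-O-succinoylquinic acid (CNP0133919.1) | O=C(O)CCC(=O)O[C@H]1[C@H](OC(=O)/C=C/c2ccc(O)c(O)c2)C[C@](O)(C(=O)O)C[C@H]1OC(=O)/C=C/c1ccc(O)c(O)c1 | target

**Count**

Total steps: 9. Longest linear sequence: 8 steps (steps 1–5 and 7–9 from quinic acid; step 6 is a one-step side branch).

**Steps most likely to fail**

1. Step 7. Oxidative addition into the electron-rich aryl bromide may be slow at a temperature the bis-acrylate tolerates. The second coupling could then stall while the acrylates oligomerise and the catalyst falls out as palladium black. The fallback sets out from 11 (with 13 as the arene source) and comes back at 14. It forms the Cα=Cβ bonds by olefin cross-metathesis instead of the Cβ–aryl bonds. Stille vinylation of 13 with tributyl(vinyl)stannane (Pd(PPh3)4, toluene, 100 °C) should give 3,4-bis(tert-butyldimethylsilyloxy)styrene F1. Cross-metathesis of 11 with excess F1 (second-generation Grubbs catalyst, CH2Cl2, 40 °C, ethylene swept out) should then give the E,E-bis-cinnamate 14. Acrylate–styrene cross-metathesis is E-selective, and acrylate–acrylate homocoupling is slow.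

2. Step 5. Amine-promoted conjugate addition to, and oligomerisation of, the acryloyl electrophile may compete with acylation of the slow axial O3–H. Longer exposure to base could then allow the succinate to shift or O1–H to be acylated. The fallback sets out from 9 and comes back at 11, using a masked acrylate. Acylation of 9 with 3-chloropropanoyl chloride (pyridine, CH2Cl2, −20 °C) carries no Michael acceptor and should give 4-methoxybenzyl 3,5-bis-O-(3-chloropropanoyl)-4-O-(4-tert-butoxy-4-oxobutanoyl)quinate F2. Dehydrochlorination of F2 with Et3N (MeCN, rt to 40 °C), when no free secondary hydroxyl remains, should deliver 11.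

3. Step 3. Acyl transfer to O4–H, crowded between two silyl ethers, may be slow enough that the carbodiimide-activated acid rearranges to the unreactive N-acylurea. The fallback sets out from 6 and comes back at 8, building the half-ester in two stages from a small cyclic anhydride. Ring-opening of succinic anhydride by 6 (DMAP, Et3N, toluene, 60 °C), as is routine for hemisuccinates of hindered secondary alcohols, should give 4-methoxybenzyl 3,5-bis-O-(tert-butyldimethylsilyl)-4-O-(3-carboxypropanoyl)quinate F3. The free acid of F3 is then esterified with tert-butyl 2,2,2-trichloroacetimidate (CH2Cl2/cyclohexane, rt, no Lewis acid, so the alcohols stay untouched) to give 8.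

**Further compounds**

F1 | step 7 | 3,4-bis(tert-butyldimethylsilyloxy)styrene | C=Cc1ccc(O[Si](C)(C)C(C)(C)C)c(O[Si](C)(C)C(C)(C)C)c1
F2 | step 5 | 4-methoxybenzyl 3,5-bis-O-(3-chloropropanoyl)-4-O-(4-tert-butoxy-4-oxobutanoyl)quinate | CC(C)(C)OC(=O)CCC(=O)O[C@H]1[C@H](OC(=O)CCCl)C[C@](O)(C(=O)OCc2ccc(OC)cc2)C[C@H]1OC(=O)CCCl
F3 | step 3 | 4-methoxybenzyl 3,5-bis-O-(tert-butyldimethylsilyl)-4-O-(3-carboxypropanoyl)quinate | O=C(O)CCC(=O)O[C@H]1[C@H](O[Si](C)(C)C(C)(C)C)C[C@](O)(C(=O)OCc2ccc(OC)cc2)C[C@H]1O[Si](C)(C)C(C)(C)C
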